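**Plan**
- Retrosynthesis (isochromene numbering C1, O2, C3, C4, C4a, C5–C8, C8a): the C6–O orsellinate ester is cut last. Ring A is then cut at C5–C4a and C6–C7 together, which releases a two-carbon acetaldehyde-enolate unit (C5–C6) and a ring B hydroxy ketone triflate. C8–C8a (Claisen) and O2–C3 (oxa-Michael) are cut after that.
- Forward: enyne side chain → ynone → ring B by 6-endo oxa-Michael closure → acylation at C8a with lactic acid acetonide → triflate at C4a → ring A by a cross-coupling/aldol annulation → ester at O6 → global desilylation.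
- Enabling feature: C4a is the carbonyl-derived carbon of a vinylogous acid (O2–C3=C4–C4a=C8a–C8=O), so it can carry a triflate for C–C coupling. The C7–OH/C8=O pair is an α-hydroxy ketone that binds zinc as an enediolate. Both new bonds are consonant with the C8 carbonyl (C5 nucleophile to C4a, C7 nucleophile to the C6 aldehyde).
- Stereochemistry: C7 is carried as a racemate and is planar in the zinc enediolate, so both enantiomers converge. The chiral zinc catalyst sets C7 and C6 (cis-diol) in the key step, and the later acylation at O6 does not break the C6–O bond.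

Key step: step 8

Assumption: the catalyst from Et2Zn and one enantiomer of ProPhenol is taken to give the (6R,7R) series; that enantiomer is chosen by trial.

Step 1
Reactants: 1 (2E)-pent-2-en-4-yn-1-ol
Product: 2 tert-butyl{[(2E)-pent-2-en-4-yn-1-yl]oxy}diphenylsilane
Conditions: TBDPSCl, imidazole, CH2Cl2, 0 °C → rt
Reagents that add atoms: tert-butyl(chloro)diphenylsilane, CC(C)(C)[Si](Cl)(c1ccccc1)c1ccccc1
Why: Silylation of a primary alcohol gives a TBDPS ether that should carry the side-chain hydroxyl to the last step; no stereocenter is involved.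

Step 2
Reactants: 2 tert-butyl{[(2E)-pent-2-en-4-yn-1-yl]oxy}diphenylsilane; 3 3-[(tert-butyldimethylsilyl)oxy]propanal
Product: 5 (6E)-1-[(tert-butyldimethylsilyl)oxy]-8-[(tert-butyldiphenylsilyl)oxy]oct-6-en-4-yn-3-ol (racemic), via lithium acetylide 4 (not isolated)
Conditions: n-BuLi, THF, −78 °C; then 3, −78 → 0 °C; H2O
Reagents that add atoms: none
Why: Deprotonation of the terminal alkyne and 1,2-addition of the acetylide to the aldehyde (alkynylation) should join the two chains; the carbinol center forms as a racemate and is oxidized away in step 3.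

Step 3
Reactants: 5 (6E)-1-[(tert-butyldimethylsilyl)oxy]-8-[(tert-butyldiphenylsilyl)oxy]oct-6-en-4-yn-3-ol
Product: 6 (6E)-1-[(tert-butyldimethylsilyl)oxy]-8-[(tert-butyldiphenylsilyl)oxy]oct-6-en-4-yn-3-one
Conditions: Dess–Martin periodinane, CH2Cl2, 0 °C → rt
Reagents that add atoms: none
Why: Dess–Martin oxidation of the propargylic alcohol should give the ynone without touching the silyl ethers or the enyne; the only stereocenter is removed.

Step 4
Reactants: 6 (6E)-1-[(tert-butyldimethylsilyl)oxy]-8-[(tert-butyldiphenylsilyl)oxy]oct-6-en-4-yn-3-one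
Product: 7 6-{(1E)-3-[(tert-butyldiphenylsilyl)oxy]prop-1-en-1-yl}-2,3-dihydro-4H-pyran-4-one
Conditions: CSA (0.2 equiv), MeOH/CH2Cl2, 0 °C → rt
Reagents that add atoms: none
Why: Acid methanolysis should remove the primary TBS ether while the TBDPS ether survives, and the freed hydroxyl closes ring B by 6-endo-dig oxa-Michael addition to the ynone β-carbon (C3); no stereocenter is formed.

Step 5
Reactants: 7 6-{(1E)-3-[(tert-butyldiphenylsilyl)oxy]prop-1-en-1-yl}-2,3-dihydro-4H-pyran-4-one; 8 2,2,5-trimethyl-1,3-dioxolan-4-one (racemic lactic acid acetonide)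
Product: 10 1-(6-{(1E)-3-[(tert-butyldiphenylsilyl)oxy]prop-1-en-1-yl}-4-hydroxy-2H-pyran-3-yl)-2-hydroxypropan-1-one (racemic; ring-enol tautomer of the β-diketone), via lithium enolate 9 (not isolated)
Conditions: LiN(iPr)2 (2.1 equiv), THF, −78 °C; then 8, −78 → −30 °C; pH 7 aqueous work-up
Reagents that add atoms: none
Why: Crossed Claisen acylation, in which the kinetic enolate at C8a (the only sp3 α-carbon) attacks the acetal-ester carbonyl of 8 and acetone is expelled, should give the free α-hydroxy β-diketone; the lactate center stays racemic, which is harmless because step 8 makes it planar.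

Step 6
Reactants: 10 1-(6-{(1E)-3-[(tert-butyldiphenylsilyl)oxy]prop-1-en-1-yl}-4-hydroxy-2H-pyran-3-yl)-2-hydroxypropan-1-one
Product: 11 6-{(1E)-3-[(tert-butyldiphenylsilyl)oxy]prop-1-en-1-yl}-3-(2-hydroxypropanoyl)-2H-pyran-4-yl trifluoromethanesulfonate (racemic)
Conditions: PhNTf2, Et3N, CH2Cl2, −20 → 0 °C
Reagents that add atoms: N-phenylbis(trifluoromethanesulfonimide), O=S(=O)(N(c1ccccc1)S(=O)(=O)C(F)(F)F)C(F)(F)F
Why: Enol triflation should occur only at the acidic ring enol oxygen on C4a (the tautomer favored as in 3-acyl-4-hydroxypyranones), because the neutral secondary alcohol does not react with PhNTf2 under amine base; no stereocenter is formed.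

Step 7
Reactants: 12 (E)-1,2-bis(tributylstannyl)ethene
Product: 14 tributyl{(E)-2-[(trimethylsilyl)oxy]ethenyl}stannane, via stannylvinyllithium 13 (not isolated)
Conditions: n-BuLi (1.0 equiv), THF, −78 °C; then Me3SiOOSiMe3, −78 → 0 °C; non-aqueous work-up
Reagents that add atoms: bis(trimethylsilyl) peroxide, C[Si](C)(C)OO[Si](C)(C)C
Why: Tin–lithium exchange followed by electrophilic oxygenation of the alkenyllithium with the silyl peroxide should give the silyl enol ether with retention of alkene geometry, which is in any case lost in step 8.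

Step 8
Reactants: 11 6-{(1E)-3-[(tert-butyldiphenylsilyl)oxy]prop-1-en-1-yl}-3-(2-hydroxypropanoyl)-2H-pyran-4-yl trifluoromethanesulfonate; 14 tributyl{(E)-2-[(trimethylsilyl)oxy]ethenyl}stannane
Product: 17 (6R,7R)-3-{(1E)-3-[(tert-butyldiphenylsilyl)oxy]prop-1-en-1-yl}-6,7-dihydroxy-7-methyl-6,7-dihydro-1H-isochromen-8(5H)-one, via silyl dienol ether 15 (not isolated), via keto aldehyde 16 (not isolated)
Conditions: Pd(PPh3)4 (5 mol %), LiCl, THF, 50 °C; then −20 °C: MeOH (1.2 equiv), Et2Zn (20 mol %)/ProPhenol (10 mol %, the antipode that gives the 6R,7R diol), THF, −20 → 4 °C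
Reagents that add atoms: none
Why: Proposed new method: zerovalent palladium inserts into the C4a–OTf bond of 11, transmetalation with 14 and reductive elimination form C5–C4a (Stille coupling, the closest known type), and the zinc alkoxide catalyst then passes the enol trimethylsilyl group of 15 to methanol, which should release keto aldehyde 16 under neutral conditions. The catalyst from Et2Zn and ProPhenol binds the C7–OH/C8=O unit as a chelated zinc enediolate and the aldehyde on its second zinc, and C7 adds to C6 (closest known type: the direct aldol of α-hydroxy ketones with aldehydes under the same two-zinc catalysts, here intramolecular and coupled to the unmasking). Ring A closes in the 6-(enolendo)-exo-trig mode. C7 is planar in the enediolate, so both enantiomers of 11 converge and the ligand pocket should select the enolate face, while the zinc bridge between the enolate oxygen on C8 and the aldehyde oxygen (closed chair-like six-membered transition state) should place the new C6–O bond axial and therefore cis to the equatorial C7–O bond. The step needs carbon–carbon coupling at C4a only, which the single C–OTf bond secures, and enolization toward C7 instead of the more acidic C5 methylene, which the bidentate binding of the hydroxy ketone to zinc secures; dehydration of the aldol is blocked because C7 is quaternary.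

Step 9
Reactants: 18 2,4-dihydroxy-6-methylbenzoic acid (orsellinic acid)
Product: 19 tert-butyldimethylsilyl 2,4-bis[(tert-butyldimethylsilyl)oxy]-6-methylbenzoate
Conditions: TBSCl (3.3 equiv), imidazole, DMF, rt
Reagents that add atoms: tert-butyl(chloro)dimethylsilane, CC(C)(C)[Si](C)(C)Cl
Why: Exhaustive silylation should protect both phenols and convert the acid into a silyl ester; no stereocenter is involved.

Step 10
Reactants: 19 tert-butyldimethylsilyl 2,4-bis[(tert-butyldimethylsilyl)oxy]-6-methylbenzoate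
Product: 20 2,4-bis[(tert-butyldimethylsilyl)oxy]-6-methylbenzoyl chloride
Conditions: (COCl)2, DMF (cat.), CH2Cl2, 0 °C → rt; used crude
Reagents that add atoms: oxalyl chloride, O=C(Cl)C(Cl)=O
Why: The silyl ester should be converted directly into the acid chloride by the chloroiminium species (acyl chloride formation under neutral conditions) while the aryl silyl ethers stay in place; no stereocenter is involved.

Step 11
Reactants: 17 (6R,7R)-3-{(1E)-3-[(tert-butyldiphenylsilyl)oxy]prop-1-en-1-yl}-6,7-dihydroxy-7-methyl-6,7-dihydro-1H-isochromen-8(5H)-one; 20 2,4-bis[(tert-butyldimethylsilyl)oxy]-6-methylbenzoyl chloride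
Product: 21 (6R,7R)-3-{(1E)-3-[(tert-butyldiphenylsilyl)oxy]prop-1-en-1-yl}-7-hydroxy-7-methyl-8-oxo-5,6,7,8-tetrahydro-1H-isochromen-6-yl 2,4-bis[(tert-butyldimethylsilyl)oxy]-6-methylbenzoate
Conditions: DMAP, Et3N, CH2Cl2, 0 °C → rt
Reagents that add atoms: none
Why: DMAP-mediated acylation with the acid chloride should take place only at the secondary C6 hydroxyl, since the tertiary C7 hydroxyl is too hindered; the C6–O bond is not broken, so the configuration is retained, and the absence of strong base avoids retro-aldol cleavage.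

Step 12
Reactants: 21 (6R,7R)-3-{(1E)-3-[(tert-butyldiphenylsilyl)oxy]prop-1-en-1-yl}-7-hydroxy-7-methyl-8-oxo-5,6,7,8-tetrahydro-1H-isochromen-6-yl 2,4-bis[(tert-butyldimethylsilyl)oxy]-6-methylbenzoate
Product: 22 Entonaemin A, (6R,7R)-7-hydroxy-3-[(1E)-3-hydroxyprop-1-en-1-yl]-7-methyl-8-oxo-5,6,7,8-tetrahydro-1H-isochromen-6-yl 2,4-dihydroxy-6-methylbenzoate
Conditions: HF·pyridine, pyridine, THF, 0 °C → rt
Reagents that add atoms: none
Why: Fluoride-mediated desilylation should remove both aryl TBS ethers and the allylic TBDPS ether in a buffered, weakly acidic medium that should not cause acyl migration to O7, retro-aldol cleavage or elimination; the stereocenters are not touched.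

**Compound list**
1 | (2E)-pent-2-en-4-yn-1-ol | C#C/C=C/CO | starting material
2 | tert-butyl{[(2E)-pent-2-en-4-yn-1-yl]oxy}diphenylsilane | C#C/C=C/CO[Si](c1ccccc1)(c1ccccc1)C(C)(C)C | intermediate
3 | 3-[(tert-butyldimethylsilyl)oxy]propanal | O=CCCO[Si](C)(C)C(C)(C)C | starting material
4 | {(3E)-5-[(tert-butyldiphenylsilyl)oxy]pent-3-en-1-yn-1-yl}lithium (lithium acetylide of 2) | [Li]C#C/C=C/CO[Si](c1ccccc1)(c1ccccc1)C(C)(C)C | intermediate
5 | (6E)-1-[(tert-butyldimethylsilyl)oxy]-8-[(tert-butyldiphenylsilyl)oxy]oct-6-en-4-yn-3-ol (racemic) | CC(C)(C)[Si](C)(C)OCCC(O)C#C/C=C/CO[Si](c1ccccc1)(c1ccccc1)C(C)(C)C | intermediate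
6 | (6E)-1-[(tert-butyldimethylsilyl)oxy]-8-[(tert-butyldiphenylsilyl)oxy]oct-6-en-4-yn-3-one | CC(C)(C)[Si](C)(C)OCCC(=O)C#C/C=C/CO[Si](c1ccccc1)(c1ccccc1)C(C)(C)C | intermediate
7 | 6-{(1E)-3-[(tert-butyldiphenylsilyl)oxy]prop-1-en-1-yl}-2,3-dihydro-4H-pyran-4-one | O=C1CCOC(/C=C/CO[Si](c2ccccc2)(c2ccccc2)C(C)(C)C)=C1 | intermediate
8 | 2,2,5-trimethyl-1,3-dioxolan-4-one (racemic) | CC1OC(C)(C)OC1=O | starting material
9 | lithium 6-{(1E)-3-[(tert-butyldiphenylsilyl)oxy]prop-1-en-1-yl}-2H-pyran-4-olate (lithium enolate of 7) | [Li]OC1=CCOC(/C=C/CO[Si](c2ccccc2)(c2ccccc2)C(C)(C)C)=C1 | intermediate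
10 | 1-(6-{(1E)-3-[(tert-butyldiphenylsilyl)oxy]prop-1-en-1-yl}-4-hydroxy-2H-pyran-3-yl)-2-hydroxypropan-1-one (racemic) | CC(O)C(=O)C1=C(O)C=C(/C=C/CO[Si](c2ccccc2)(c2ccccc2)C(C)(C)C)OC1 | intermediate
11 | 6-{(1E)-3-[(tert-butyldiphenylsilyl)oxy]prop-1-en-1-yl}-3-(2-hydroxypropanoyl)-2H-pyran-4-yl trifluoromethanesulfonate (racemic) | CC(O)C(=O)C1=C(OS(=O)(=O)C(F)(F)F)C=C(/C=C/CO[Si](c2ccccc2)(c2ccccc2)C(C)(C)C)OC1 | intermediate
12 | (E)-1,2-bis(tributylstannyl)ethene | CCCC[Sn](CCCC)(CCCC)/C=C/[Sn](CCCC)(CCCC)CCCC | starting material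
13 | [(E)-2-(tributylstannyl)ethenyl]lithium | [Li]/C=C/[Sn](CCCC)(CCCC)CCCC | intermediate
14 | tributyl{(E)-2-[(trimethylsilyl)oxy]ethenyl}stannane | C[Si](C)(C)O/C=C/[Sn](CCCC)(CCCC)CCCC | intermediate
15 | 1-(6-{(1E)-3-[(tert-butyldiphenylsilyl)oxy]prop-1-en-1-yl}-4-{(E)-2-[(trimethylsilyl)oxy]ethenyl}-2H-pyran-3-yl)-2-hydroxypropan-1-one (racemic) | CC(O)C(=O)C1=C(/C=C/O[Si](C)(C)C)C=C(/C=C/CO[Si](c2ccccc2)(c2ccccc2)C(C)(C)C)OC1 | intermediate
16 | (6-{(1E)-3-[(tert-butyldiphenylsilyl)oxy]prop-1-en-1-yl}-3-(2-hydroxypropanoyl)-2H-pyran-4-yl)acetaldehyde (racemic) | CC(O)C(=O)C1=C(CC=O)C=C(/C=C/CO[Si](c2ccccc2)(c2ccccc2)C(C)(C)C)OC1 | intermediate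
17 | (6R,7R)-3-{(1E)-3-[(tert-butyldiphenylsilyl)oxy]prop-1-en-1-yl}-6,7-dihydroxy-7-methyl-6,7-dihydro-1H-isochromen-8(5H)-one | O[C@@H]1CC2=C(COC(/C=C/CO[Si](c3ccccc3)(c3ccccc3)C(C)(C)C)=C2)C(=O)[C@]1(C)O | intermediate
18 | 2,4-dihydroxy-6-methylbenzoic acid (orsellinic acid) | Cc1cc(O)cc(O)c1C(=O)O | starting material
19 | tert-butyldimethylsilyl 2,4-bis[(tert-butyldimethylsilyl)oxy]-6-methylbenzoate | Cc1cc(O[Si](C)(C)C(C)(C)C)cc(O[Si](C)(C)C(C)(C)C)c1C(=O)O[Si](C)(C)C(C)(C)C | intermediate
20 | 2,4-bis[(tert-butyldimethylsilyl)oxy]-6-methylbenzoyl chloride | Cc1cc(O[Si](C)(C)C(C)(C)C)cc(O[Si](C)(C)C(C)(C)C)c1C(=O)Cl | intermediate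
21 | (6R,7R)-3-{(1E)-3-[(tert-butyldiphenylsilyl)oxy]prop-1-en-1-yl}-7-hydroxy-7-methyl-8-oxo-5,6,7,8-tetrahydro-1H-isochromen-6-yl 2,4-bis[(tert-butyldimethylsilyl)oxy]-6-methylbenzoate | Cc1cc(O[Si](C)(C)C(C)(C)C)cc(O[Si](C)(C)C(C)(C)C)c1C(=O)O[C@@H]1CC2=C(COC(/C=C/CO[Si](c3ccccc3)(c3ccccc3)C(C)(C)C)=C2)C(=O)[C@]1(C)O | intermediate
22 | Entonaemin A | Cc1cc(O)cc(O)c1C(=O)O[C@@H]1CC2=C(COC(/C=C/CO)=C2)C(=O)[C@]1(C)O | target

**Step count:** 12 steps in total. The longest linear sequence is 9 steps (steps 1, 2, 3, 4, 5, 6, 8, 11, 12).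

**Steps most likely to fail**

Step 8 (proposed new method). The relay may stall or lose stereocontrol: the silyl dienol ether may be unmasked too slowly, the zinc catalyst may be deactivated by tin and lithium salts or phosphine, or a salt-promoted background aldol may erode enantio- and diastereoselectivity. The fallback uses known reactions in separate operations, sets out from 11 and comes back at 17. Stille coupling of 11 with commercial tributyl[(Z)-2-ethoxyethenyl]stannane (Pd(PPh3)4, LiCl, THF) gives the (Z)-enol ether F1. Mild acid hydrolysis of F1 (PPTS, wet acetone) gives keto aldehyde 16, which is now isolated and purified. The direct aldol with the catalyst from Et2Zn and the same ProPhenol enantiomer (4 Å molecular sieves, THF) is then run on pure 16 and gives 17.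

Step 5. The enolate may deprotonate the dioxolanone instead of attacking its carbonyl, O-acylation may compete, and the free α-hydroxy β-diketone may cyclize with loss of water to a fused furanone during work-up. The fallback sets out from 7 and comes back at 11 with the hydroxyl protected until the end. Aldol addition of enolate 9 to 2-[(tert-butyldimethylsilyl)oxy]propanal gives β-hydroxy ketone F2, Dess–Martin oxidation gives the O-silyl diketone F3, Tf2O and pyridine give the O-silyl triflate F4, and HF·pyridine removes the secondary TBS ether to give 11.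

Step 11. Acylation of a hindered secondary alcohol next to a quaternary carbon by a 2,6-disubstituted aroyl chloride may be slow, so that retro-aldol cleavage, acyl migration to O7 or β-elimination gain ground under prolonged exposure to amine base. The fallback sets out from 17 and comes back at 21 by activating the oxygen instead of the acyl donor. Bu2SnO in toluene at reflux with removal of water converts the cis-diol into the dibutylstannylene acetal F5, and F5 reacts with 20 at room temperature under neutral conditions at the secondary oxygen to give 21 after aqueous work-up.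

**Further compounds**
F1 | step 8 | 1-(6-{(1E)-3-[(tert-butyldiphenylsilyl)oxy]prop-1-en-1-yl}-4-[(Z)-2-ethoxyethenyl]-2H-pyran-3-yl)-2-hydroxypropan-1-one (racemic) | CCO/C=C\C1=C(C(=O)C(C)O)COC(/C=C/CO[Si](c2ccccc2)(c2ccccc2)C(C)(C)C)=C1
F2 | step 5 | 3-{2-[(tert-butyldimethylsilyl)oxy]-1-hydroxypropyl}-6-{(1E)-3-[(tert-butyldiphenylsilyl)oxy]prop-1-en-1-yl}-2,3-dihydro-4H-pyran-4-one (mixture of diastereomers) | CC(O[Si](C)(C)C(C)(C)C)C(O)C1COC(/C=C/CO[Si](c2ccccc2)(c2ccccc2)C(C)(C)C)=CC1=O
F3 | step 5 | 2-[(tert-butyldimethylsilyl)oxy]-1-(6-{(1E)-3-[(tert-butyldiphenylsilyl)oxy]prop-1-en-1-yl}-4-hydroxy-2H-pyran-3-yl)propan-1-one (racemic) | CC(O[Si](C)(C)C(C)(C)C)C(=O)C1=C(O)C=C(/C=C/CO[Si](c2ccccc2)(c2ccccc2)C(C)(C)C)OC1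
F4 | step 5 | 3-{2-[(tert-butyldimethylsilyl)oxy]propanoyl}-6-{(1E)-3-[(tert-butyldiphenylsilyl)oxy]prop-1-en-1-yl}-2H-pyran-4-yl trifluoromethanesulfonate (racemic) | CC(O[Si](C)(C)C(C)(C)C)C(=O)C1=C(OS(=O)(=O)C(F)(F)F)C=C(/C=C/CO[Si](c2ccccc2)(c2ccccc2)C(C)(C)C)OC1
F5 | step 11 | 6,7-O-dibutylstannylene acetal of 17 | CCCC[Sn]1(CCCC)O[C@@H]2CC3=C(COC(/C=C/CO[Si](c4ccccc4)(c4ccccc4)C(C)(C)C)=C3)C(=O)[C@]2(C)O1
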